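The route rests on cutting the lactone-side trisubstituted olefin. In the target, the methoxy oxygen, the methoxy-bearing carbon, both olefinic carbons and the vinylic methyl carbon (cis to the methoxy-bearing carbon) are the five atoms O1–C5–C4–C3–C2 of a furan-2(5H)-one ring. Ring-closing metathesis of an allylic 2-methylidene ester therefore forms that C=C bond and a temporary butenolide in one operation and fixes the olefin geometry. The precursor is the ester of (3S,5E)-8-(furan-3-yl)-5-methylocta-1,5-dien-3-ol with 5,5-dimethoxy-2-methylidenepentanoic acid. Reductive ring opening, O-methylation and deoxygenation of the former acyl carbon give the E-olefin; the hydroxy lactone is then built from the unmasked aldehyde under tartrate control.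

Key step: step 10

Remark: the two centres of the hydroxy lactone are too far from the methoxy centre for substrate control, so they are set by reagent control, which means the carbinol epimers formed in step 17 are resolved in step 18 and at most half of that material goes forward.

Step 1
Reactants: 1 (S)-epichlorohydrin, (2S)-2-(chloromethyl)oxirane; 2 ethynyltrimethylsilane
Product: 3 (2S)-1-chloro-5-(trimethylsilyl)pent-4-yn-2-ol
Conditions: 2, n-BuLi, THF, −78 °C; BF3·OEt2; then 1, −78 °C
Reagents that add atoms: none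
Why: BF3-promoted SN2 opening of the epoxide by the lithium acetylide (Yamaguchi alkynylation) should occur at the unsubstituted ring CH2 faster than chloride displacement and leaves the C–O bond of the stereocentre intact, so the (S) configuration of 1 is carried over.

Step 2
Reactants: 3 (2S)-1-chloro-5-(trimethylsilyl)pent-4-yn-2-ol
Product: 6 (3S)-hex-1-en-5-yn-3-ol, via silyl alkynyl oxirane 4 (not isolated), via silyl enynol 5 (not isolated)
Conditions: Me3S+ I−, n-BuLi, THF, −20 °C → rt; then MeOH, K2CO3, rt
Reagents that add atoms: trimethylsulfonium iodide, C[S+](C)C.[I-]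
Why: Excess dimethylsulfonium methylide should close the chlorohydrin to epoxide 4, open it at CH2 and eliminate dimethyl sulfide (one-carbon epoxide-to-allylic-alcohol homologation) without touching the carbinol C–O bond, and methanolic K2CO3 then cleaves the alkynyl C–Si bond (protodesilylation).

Step 3
Reactants: 6 (3S)-hex-1-en-5-yn-3-ol
Product: 8 (3S,5E)-6-iodo-5-methylhexa-1,5-dien-3-ol, via alkenylalane 7 (not isolated)
Conditions: Me3Al (3 equiv), Cp2ZrCl2 (0.25 equiv), CH2Cl2, 0 °C → rt; then I2, THF, −30 → 0 °C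
Reagents that add atoms: trimethylaluminium, C[Al](C)C; iodine, II
Why: Negishi zirconium-catalysed carboalumination adds methyl and aluminium syn across the terminal alkyne with methyl on the internal carbon, and iodinolysis of the C–Al bond with retention should give the (E)-iodide; the hydroxyl is held as its aluminium alkoxide and the monosubstituted alkene is not expected to react.

Step 4
Reactants: 9 furan-3-carbaldehyde
Product: 10 3-ethenylfuran
Conditions: Ph3P+CH3 Br−, n-BuLi, THF, 0 °C → rt; filtered through silica (pentane) and used as a solution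
Reagents that add atoms: methyltriphenylphosphonium bromide, C[P+](c1ccccc1)(c1ccccc1)c1ccccc1.[Br-]
Why: Wittig methylenation of an aromatic aldehyde is reliable, and using the volatile, polymerisation-prone vinylfuran directly as a solution avoids losses.

Step 5
Reactants: 10 3-ethenylfuran; 8 (3S,5E)-6-iodo-5-methylhexa-1,5-dien-3-ol
Product: 12 (3S,5E)-8-(furan-3-yl)-5-methylocta-1,5-dien-3-ol, via B-alkyl borane 11 (not isolated)
Conditions: 10 (1.3 equiv), 9-BBN-H (1.2 equiv), THF, 0 °C → rt; then 8, Pd(dppf)Cl2 (5 mol%), AsPh3, Cs2CO3, DMF–H2O, rt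
Reagents that add atoms: none
Why: Anti-Markovnikov hydroboration of the vinyl group followed by B-alkyl Suzuki–Miyaura coupling, which retains the geometry of the alkenyl iodide, should give the E-trisubstituted olefin; the slight excess of 10 consumes all B–H so the vinyl group of 8 is spared, and the free alcohol is tolerated.

Step 6
Reactants: 13 triethyl phosphonoacetate; 14 3-bromo-1,1-dimethoxypropane
Product: 15 ethyl 2-(diethoxyphosphoryl)-5,5-dimethoxypentanoate
Conditions: 13 (1.5 equiv), NaH, DMF, 0 °C; then 14, 60 °C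
Reagents that add atoms: none
Why: SN2 alkylation of the stabilised phosphonoacetate anion with a primary bromide; an excess of 13 limits dialkylation and the acetal is inert to base.

Step 7
Reactants: 15 ethyl 2-(diethoxyphosphoryl)-5,5-dimethoxypentanoate
Product: 16 ethyl 5,5-dimethoxy-2-methylidenepentanoate
Conditions: aq. HCHO, K2CO3, H2O–THF, rt
Reagents that add atoms: formaldehyde, C=O
Why: Horner–Wadsworth–Emmons olefination with formaldehyde is the standard route from 2-alkylphosphonoacetates to 2-alkylacrylates and creates no geometric isomers.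

Step 8
Reactants: 16 ethyl 5,5-dimethoxy-2-methylidenepentanoate
Product: 17 5,5-dimethoxy-2-methylidenepentanoic acid
Conditions: LiOH, THF–H2O, rt; cold dilute HCl to pH 4; used at once
Reagents that add atoms: lithium hydroxide, [Li+].[OH-]
Why: Saponification in a non-nucleophilic cosolvent avoids conjugate addition to the acrylate, and acidification only to pH 4 in the cold keeps the dimethyl acetal intact.

Step 9
Reactants: 12 (3S,5E)-8-(furan-3-yl)-5-methylocta-1,5-dien-3-ol; 17 5,5-dimethoxy-2-methylidenepentanoic acid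
Product: 18 (3S,5E)-8-(furan-3-yl)-5-methylocta-1,5-dien-3-yl 5,5-dimethoxy-2-methylidenepentanoate
Conditions: DCC, DMAP (cat.), CH2Cl2, 0 °C → rt
Reagents that add atoms: none
Why: Steglich esterification acylates the hydroxyl oxygen without breaking the carbinol C–O bond, so the (S) centre is retained, and the neutral conditions spare the acetal and the furan.

Step 10
Reactants: 18 (3S,5E)-8-(furan-3-yl)-5-methylocta-1,5-dien-3-yl 5,5-dimethoxy-2-methylidenepentanoate
Product: 19 (5S)-3-(3,3-dimethoxypropyl)-5-[(2E)-5-(furan-3-yl)-2-methylpent-2-en-1-yl]furan-2(5H)-one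
Conditions: second-generation Grubbs catalyst (H2IMes)(PCy3)Cl2Ru=CHPh (5 mol%), toluene (5 mM), 80 °C, argon sparge
Reagents that add atoms: none
Why: The catalyst should first exchange its benzylidene with the monosubstituted vinyl group of 18, the most accessible olefin, to give a ruthenium alkylidene at the carbinol-side CH. This alkylidene adds across the 1,1-disubstituted acrylate C=CH2 by intramolecular [2+2] cycloaddition, and cycloreversion of the ruthenacyclobutane releases the butenolide and Ru=CH2, which re-enters the cycle with loss of ethene. The closest known reaction type is the ring-closing metathesis of allyl 2-alkylacrylates to 3-substituted furan-2(5H)-ones. The five-membered ring is closed by forming the C3=C4 double bond between the acrylate α-carbon and the former vinyl CH, so the ring holds the acyl carbon and C5 cis. No stereocentre is formed, and the (S) centre at C5 is an sp3 spectator whose bonds are not broken. The step needs the two terminal olefins to react in preference to the trisubstituted olefin, which loads slowly and could only close a cyclobutene, and needs ring closure to beat dimerisation, which high dilution and removal of ethene secure.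

Step 11
Reactants: 19 (5S)-3-(3,3-dimethoxypropyl)-5-[(2E)-5-(furan-3-yl)-2-methylpent-2-en-1-yl]furan-2(5H)-one
Product: 20 (2Z,4S,6E)-2-(3,3-dimethoxypropyl)-9-(furan-3-yl)-6-methylnona-2,6-diene-1,4-diol
Conditions: iBu2AlH (4 equiv), CH2Cl2, −78 → 0 °C; aq. potassium sodium tartrate
Reagents that add atoms: none
Why: Twofold 1,2-hydride reduction of the unsaturated lactone (through the lactol) opens the ring to the ene-diol with the ring-imposed Z geometry, without conjugate reduction and, at or below 0 °C, without touching the dimethyl acetal.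

Step 12
Reactants: 20 (2Z,4S,6E)-2-(3,3-dimethoxypropyl)-9-(furan-3-yl)-6-methylnona-2,6-diene-1,4-diol
Product: 21 (2Z,4S,6E)-1-{[tert-butyl(diphenyl)silyl]oxy}-2-(3,3-dimethoxypropyl)-9-(furan-3-yl)-6-methylnona-2,6-dien-4-ol
Conditions: tBuPh2SiCl (1.05 equiv), imidazole, CH2Cl2, −20 → 0 °C
Reagents that add atoms: tert-butyl(chloro)diphenylsilane, CC(C)(C)[Si](Cl)(c1ccccc1)c1ccccc1
Why: Silyl ether formation with a bulky chlorosilane should select the primary allylic hydroxyl over the more hindered secondary one.

Step 13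
Reactants: 21 (2Z,4S,6E)-1-{[tert-butyl(diphenyl)silyl]oxy}-2-(3,3-dimethoxypropyl)-9-(furan-3-yl)-6-methylnona-2,6-dien-4-ol
Product: 22 tert-butyl{[(2Z,4S,6E)-2-(3,3-dimethoxypropyl)-9-(furan-3-yl)-4-methoxy-6-methylnona-2,6-dien-1-yl]oxy}diphenylsilane
Conditions: MeI (excess), NaH, THF–DMF, 0 °C → rt
Reagents that add atoms: iodomethane, CI
Why: Williamson etherification at oxygen leaves the (S) centre unchanged, and with iodomethane present before the base the alkoxide should be methylated faster than the bulky silyl group can migrate across the Z-olefin.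

Step 14
Reactants: 22 tert-butyl{[(2Z,4S,6E)-2-(3,3-dimethoxypropyl)-9-(furan-3-yl)-4-methoxy-6-methylnona-2,6-dien-1-yl]oxy}diphenylsilane
Product: 23 (2Z,4S,6E)-2-(3,3-dimethoxypropyl)-9-(furan-3-yl)-4-methoxy-6-methylnona-2,6-dien-1-ol
Conditions: Bu4NF, THF, rt
Reagents that add atoms: none
Why: Fluoride-mediated desilylation is orthogonal to the methyl ether, the acetal, the furan and both olefins.

Step 15
Reactants: 23 (2Z,4S,6E)-2-(3,3-dimethoxypropyl)-9-(furan-3-yl)-4-methoxy-6-methylnona-2,6-dien-1-ol
Product: 25 3-[(3E,6S,7E)-6,11,11-trimethoxy-4,8-dimethylundeca-3,7-dien-1-yl]furan, via allylic mesylate 24 (not isolated)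
Conditions: MsCl, Et3N, CH2Cl2, −30 °C; crude, then LiEt3BH (3 equiv), THF, −78 → 0 °C
Reagents that add atoms: none
Why: Sulfonylation followed by direct SN2 hydride displacement at the unhindered primary allylic carbon turns CH2OH into the vinylic methyl without moving the double bond, and because methyl ranks below the chain CH2 the olefin becomes E by descriptor only, not by any change in shape.

Step 16
Reactants: 25 3-[(3E,6S,7E)-6,11,11-trimethoxy-4,8-dimethylundeca-3,7-dien-1-yl]furan
Product: 26 (4E,6S,8E)-11-(furan-3-yl)-6-methoxy-4,8-dimethylundeca-4,8-dienal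
Conditions: PPTS (0.2 equiv), acetone–H2O (9:1), 45 °C
Reagents that add atoms: water, O
Why: Mild acid-catalysed acetal hydrolysis goes through an oxocarbenium ion that forms far more readily than the allyl cation from the secondary allylic methyl ether, so that ether and the 3-alkylfuran should survive.

Step 17
Reactants: 26 (4E,6S,8E)-11-(furan-3-yl)-6-methoxy-4,8-dimethylundeca-4,8-dienal
Product: 27 (3RS,6E,8S,10E)-13-(furan-3-yl)-8-methoxy-2,6,10-trimethyltrideca-1,6,10-trien-3-ol (both C3 epimers)
Conditions: CH2=C(CH3)MgBr, THF, −78 °C; aq. NH4Cl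
Reagents that add atoms: isopropenylmagnesium bromide, C=C(C)[Mg]Br
Why: Grignard 1,2-addition to the unhindered aldehyde is reliable, and no facial control is expected because the nearest stereocentre is five atoms away, so both carbinol epimers form and are resolved in step 18.

Step 18
Reactants: 27 (3RS,6E,8S,10E)-13-(furan-3-yl)-8-methoxy-2,6,10-trimethyltrideca-1,6,10-trien-3-ol (both C3 epimers)
Product: 28 (1R,4E,6S,8E)-11-(furan-3-yl)-6-methoxy-4,8-dimethyl-1-[(2S)-2-methyloxiran-2-yl]undeca-4,8-dien-1-ol
Conditions: Ti(OiPr)4 (0.2 equiv), D-(−)-diisopropyl tartrate (0.25 equiv), tBuOOH (0.5 equiv), 4 Å MS, CH2Cl2, −20 °C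
Reagents that add atoms: tert-butyl hydroperoxide, CC(C)(C)OO
Why: In the Sharpless kinetic-resolution epoxidation the D-(−)-tartrate titanium complex should epoxidise only the (3R) epimer of this 2-methyl allylic alcohol, on the olefin face that makes the oxirane carbon (S) and with the usual erythro relationship to the carbinol, while the (3S) epimer is recovered and the undirected trisubstituted olefins and the furan are left alone.

Step 19
Reactants: 28 (1R,4E,6S,8E)-11-(furan-3-yl)-6-methoxy-4,8-dimethyl-1-[(2S)-2-methyloxiran-2-yl]undeca-4,8-dien-1-ol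
Product: 30 (5S)-5-[(1R,4E,6S,8E)-11-(furan-3-yl)-1-hydroxy-6-methoxy-4,8-dimethylundeca-4,8-dien-1-yl]-5-methyloxolan-2-one (target), via dihydroxy acid 29 (not isolated)
Conditions: CH3CO2H, LiN(iPr)2 (2 equiv per acid, no excess), THF–DMPU, 0 °C; 28, 45 °C; then aq. HCl to pH 3, rt
Reagents that add atoms: acetic acid, CC(=O)O
Why: Opening of the epoxide by the acetic acid dianion at the unsubstituted oxirane CH2 (SN2) breaks no bond at either stereocentre, and the tertiary γ-hydroxy acid should close spontaneously to the γ-lactone on acidification (lactonisation), giving the (5S,1'R) hydroxy lactone.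

Compound list
1 | (S)-epichlorohydrin, (2S)-2-(chloromethyl)oxirane | ClC[C@@H]1CO1 | starting material
2 | ethynyltrimethylsilane | C#C[Si](C)(C)C | starting material
3 | (2S)-1-chloro-5-(trimethylsilyl)pent-4-yn-2-ol | ClC[C@@H](O)CC#C[Si](C)(C)C | intermediate
4 | trimethyl{3-[(2S)-oxiran-2-yl]prop-1-yn-1-yl}silane | C1[C@@H](O1)CC#C[Si](C)(C)C | intermediate (not isolated)
5 | (3S)-6-(trimethylsilyl)hex-1-en-5-yn-3-ol | C=C[C@@H](O)CC#C[Si](C)(C)C | intermediate (not isolated)
6 | (3S)-hex-1-en-5-yn-3-ol | C=C[C@@H](O)CC#C | intermediate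
7 | dimethylaluminium (3S,5E)-6-(dimethylalumanyl)-5-methylhexa-1,5-dien-3-olate | C=C[C@@H](O[Al](C)C)C/C(C)=C/[Al](C)C | intermediate (not isolated)
8 | (3S,5E)-6-iodo-5-methylhexa-1,5-dien-3-ol | C=C[C@@H](O)C/C(C)=C/I | intermediate
9 | furan-3-carbaldehyde | O=Cc1ccoc1 | starting material
10 | 3-ethenylfuran | C=Cc1ccoc1 | intermediate
11 | 9-[2-(furan-3-yl)ethyl]-9-borabicyclo[3.3.1]nonane | c1cc(CCB2C3CCCC2CCC3)co1 | intermediate (not isolated)
12 | (3S,5E)-8-(furan-3-yl)-5-methylocta-1,5-dien-3-ol | C=C[C@@H](O)C/C(C)=C/CCc1ccoc1 | intermediate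
13 | triethyl phosphonoacetate | CCOC(=O)CP(=O)(OCC)OCC | starting material
14 | 3-bromo-1,1-dimethoxypropane | COC(CCBr)OC | starting material
15 | ethyl 2-(diethoxyphosphoryl)-5,5-dimethoxypentanoate | CCOC(=O)C(CCC(OC)OC)P(=O)(OCC)OCC | intermediate
16 | ethyl 5,5-dimethoxy-2-methylidenepentanoate | C=C(CCC(OC)OC)C(=O)OCC | intermediate
17 | 5,5-dimethoxy-2-methylidenepentanoic acid | C=C(CCC(OC)OC)C(=O)O | intermediate
18 | (3S,5E)-8-(furan-3-yl)-5-methylocta-1,5-dien-3-yl 5,5-dimethoxy-2-methylidenepentanoate | C=C(CCC(OC)OC)C(=O)O[C@H](C=C)C/C(C)=C/CCc1ccoc1 | intermediate (key-step precursor)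
19 | (5S)-3-(3,3-dimethoxypropyl)-5-[(2E)-5-(furan-3-yl)-2-methylpent-2-en-1-yl]furan-2(5H)-one | O=C1O[C@@H](C/C(C)=C/CCc2ccoc2)C=C1CCC(OC)OC | intermediate (key-step product)
20 | (2Z,4S,6E)-2-(3,3-dimethoxypropyl)-9-(furan-3-yl)-6-methylnona-2,6-diene-1,4-diol | OC/C(CCC(OC)OC)=C\[C@@H](O)C/C(C)=C/CCc1ccoc1 | intermediate
21 | (2Z,4S,6E)-1-{[tert-butyl(diphenyl)silyl]oxy}-2-(3,3-dimethoxypropyl)-9-(furan-3-yl)-6-methylnona-2,6-dien-4-ol | CC(C)(C)[Si](OC/C(CCC(OC)OC)=C\[C@@H](O)C/C(C)=C/CCc1ccoc1)(c1ccccc1)c1ccccc1 | intermediate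
22 | tert-butyl{[(2Z,4S,6E)-2-(3,3-dimethoxypropyl)-9-(furan-3-yl)-4-methoxy-6-methylnona-2,6-dien-1-yl]oxy}diphenylsilane | CC(C)(C)[Si](OC/C(CCC(OC)OC)=C\[C@@H](OC)C/C(C)=C/CCc1ccoc1)(c1ccccc1)c1ccccc1 | intermediate
23 | (2Z,4S,6E)-2-(3,3-dimethoxypropyl)-9-(furan-3-yl)-4-methoxy-6-methylnona-2,6-dien-1-ol | OC/C(CCC(OC)OC)=C\[C@@H](OC)C/C(C)=C/CCc1ccoc1 | intermediate
24 | (2Z,4S,6E)-2-(3,3-dimethoxypropyl)-9-(furan-3-yl)-4-methoxy-6-methylnona-2,6-dien-1-yl methanesulfonate | CS(=O)(=O)OC/C(CCC(OC)OC)=C\[C@@H](OC)C/C(C)=C/CCc1ccoc1 | intermediate (not isolated)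
25 | 3-[(3E,6S,7E)-6,11,11-trimethoxy-4,8-dimethylundeca-3,7-dien-1-yl]furan | C/C(CCC(OC)OC)=C\[C@@H](OC)C/C(C)=C/CCc1ccoc1 | intermediate
26 | (4E,6S,8E)-11-(furan-3-yl)-6-methoxy-4,8-dimethylundeca-4,8-dienal | O=CCC/C(C)=C/[C@@H](OC)C/C(C)=C/CCc1ccoc1 | intermediate
27 | (3RS,6E,8S,10E)-13-(furan-3-yl)-8-methoxy-2,6,10-trimethyltrideca-1,6,10-trien-3-ol, both C3 epimers | C=C(C)C(O)CC/C(C)=C/[C@@H](OC)C/C(C)=C/CCc1ccoc1 | intermediate
28 | (1R,4E,6S,8E)-11-(furan-3-yl)-6-methoxy-4,8-dimethyl-1-[(2S)-2-methyloxiran-2-yl]undeca-4,8-dien-1-ol | C[C@]1(CO1)[C@H](O)CC/C(C)=C/[C@@H](OC)C/C(C)=C/CCc1ccoc1 | intermediate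
29 | (4S,5R,8E,10S,12E)-15-(furan-3-yl)-4,5-dihydroxy-10-methoxy-4,8,12-trimethylpentadeca-8,12-dienoic acid | C[C@](O)(CCC(=O)O)[C@H](O)CC/C(C)=C/[C@@H](OC)C/C(C)=C/CCc1ccoc1 | intermediate (not isolated)
30 | (5S)-5-[(1R,4E,6S,8E)-11-(furan-3-yl)-1-hydroxy-6-methoxy-4,8-dimethylundeca-4,8-dien-1-yl]-5-methyloxolan-2-one | CO[C@H](/C=C(\C)CC[C@@H](O)[C@]1(C)CCC(=O)O1)C/C(C)=C/CCc1ccoc1 | target

Total step count: 19. Longest linear sequence: 15 steps (steps 1, 2, 3, 5, 9, 10 and 11 to 19).

Steps most likely to fail

Step 10 carries the main risk. Turnover at the electron-poor 1,1-disubstituted acrylate may be slow, so that intermolecular metathesis of the vinyl groups, carbonyl chelation of the ruthenium alkylidene and hydride-induced double-bond migration compete with ring closure. The fallback keeps a temporary ring that fixes the geometry but moves the tether to silicon; it sets out from 12 and 16 and comes back to the route at 20. Reduction of 16 with iBu2AlH should give 2-(3,3-dimethoxypropyl)prop-2-en-1-ol F1. Alcohol 12 is silylated with iPr2SiCl2 and imidazole, and the chlorosilane is capped with F1 to give the mixed bis(alkoxy)di(propan-2-yl)silane F2. Ring-closing metathesis with the same catalyst, now between a vinyl group and an electron-rich allylic ether olefin, should close the seven-membered (4S)-4,7-dihydro-1,3,2-dioxasilepine F3, in which the two oxygen-bearing carbons are again forced cis. Bu4NF then releases diol 20.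

Step 18 may suffer from an insufficient rate difference between the two carbinol epimers and from titanium-assisted opening of the acid-sensitive 2,2-disubstituted epoxide; it also uses at most half of the material. The fallback sets out from 27 and comes back at 28. Dess–Martin periodinane oxidation of the epimer mixture should give (6E,8S,10E)-13-(furan-3-yl)-8-methoxy-2,6,10-trimethyltrideca-1,6,10-trien-3-one F4. CBS reduction with the (S)-2-methyl-oxazaborolidine and BH3·SMe2, in which the isopropenyl group acts as the large substituent, should give the (3R)-alcohol F5. Hydroxyl-directed epoxidation with VO(acac)2 and tBuOOH, erythro-selective for 2-substituted allylic alcohols through A(1,2) strain, then gives 28.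

Step 19 may stall because the aggregated dilithioacetate is a weak nucleophile toward an oxirane CH2 next to a fully substituted carbon, and residual amide base may isomerise the epoxide to an allylic alcohol. The fallback sets out from 28 and comes back at 30. LiCH2CN (from MeCN and n-BuLi, THF, −78 → 0 °C) should open the epoxide at CH2 to give (4S,5R,8E,10S,12E)-15-(furan-3-yl)-4,5-dihydroxy-10-methoxy-4,8,12-trimethylpentadeca-8,12-dienenitrile F6. KOH in aqueous ethanol at reflux hydrolyses the nitrile, and acidification to pH 3 closes the γ-lactone 30.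

Further compounds
F1 | step 10 | 2-(3,3-dimethoxypropyl)prop-2-en-1-ol | C=C(CO)CCC(OC)OC
F2 | step 10 | {[2-(3,3-dimethoxypropyl)prop-2-en-1-yl]oxy}{[(3S,5E)-8-(furan-3-yl)-5-methylocta-1,5-dien-3-yl]oxy}di(propan-2-yl)silane | C=C(CCC(OC)OC)CO[Si](C(C)C)(C(C)C)O[C@H](C=C)C/C(C)=C/CCc1ccoc1
F3 | step 10 | (4S)-6-(3,3-dimethoxypropyl)-4-[(2E)-5-(furan-3-yl)-2-methylpent-2-en-1-yl]-2,2-di(propan-2-yl)-4,7-dihydro-1,3,2-dioxasilepine | CC(C)[Si]1(C(C)C)OCC(CCC(OC)OC)=C[C@H](C/C(C)=C/CCc2ccoc2)O1
F4 | step 18 | (6E,8S,10E)-13-(furan-3-yl)-8-methoxy-2,6,10-trimethyltrideca-1,6,10-trien-3-one | C=C(C)C(=O)CC/C(C)=C/[C@@H](OC)C/C(C)=C/CCc1ccoc1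
F5 | step 18 | (3R,6E,8S,10E)-13-(furan-3-yl)-8-methoxy-2,6,10-trimethyltrideca-1,6,10-trien-3-ol | C=C(C)[C@H](O)CC/C(C)=C/[C@@H](OC)C/C(C)=C/CCc1ccoc1
F6 | step 19 | (4S,5R,8E,10S,12E)-15-(furan-3-yl)-4,5-dihydroxy-10-methoxy-4,8,12-trimethylpentadeca-8,12-dienenitrile | C[C@](O)(CCC#N)[C@H](O)CC/C(C)=C/[C@@H](OC)C/C(C)=C/CCc1ccoc1
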